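Everything rests on cutting the bond between the spiro carbon of the cyclohexanetrione ring and the ring CH2 that hangs on the cyclopentane. That spiro carbon lies between two carbonyl carbons, so it is a twofold carbon nucleophile and, one tautomer back, a free position of a phloroglucinol. The precursor is therefore a flat acyl(methyl)phloroglucinol that carries, through the other ring CH2, an all-cis cyclopentane with a bromomethyl arm, made from (R)-linalool by a zinc-ene cyclisation. In one pot, ligand-controlled dearomative prenylation builds the C(Me)(prenyl) centre and the liberated dienolate closes the cyclohexane on the bromide, creating the spiro centre. Radical hydration of an exocyclic methylene ends the route.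

Key step: step 7

Remark: the enolised triketone is written in the tautomer of the target SMILES (its tautomers interconvert and carry no stereo-information). The ligand antipode needed in step 7 is assumed to be (R,R); if a test reaction shows the opposite sense, the equally available (S,S) form is used.

Step 1
Reactants: 1 2-methylphloroglucinol; 2 (S)-2-methylbutanoyl chloride
Product: 3 (2S)-2-methyl-1-(2,4,6-trihydroxy-3-methylphenyl)butan-1-one
Conditions: AlCl3 (3.5 equiv), CH2Cl2/PhNO2, 0 °C to rt; aq. HCl
Reagents that add atoms: none
Why: Friedel–Crafts acylation of the very electron-rich arene at one of its two equivalent free positions; the product ketone is deactivated by chelation against a second acylation, and the low temperature should keep the α-stereocentre of the acyl group from enolising.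

Step 2
Reactants: 4 (R)-(−)-linalool
Product: 5 (2E,6R)-2,6-dimethylocta-2,7-diene-1,6-diol
Conditions: SeO2 (cat.), t-BuOOH, salicylic acid (cat.), CH2Cl2, 0 °C to rt; then NaBH4, MeOH, 0 °C
Reagents that add atoms: tert-butyl hydroperoxide CC(C)(C)OO
Why: Riley allylic oxidation (ene reaction, then [2,3]-shift) attacks the (E)-methyl group of the trisubstituted alkene; the vinyl group has no allylic hydrogen, borohydride returns over-oxidised enal to the alcohol, and the carbinol stereocentre is not touched.

Step 3
Reactants: 5 (2E,6R)-2,6-dimethylocta-2,7-diene-1,6-diol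
Product: 6 (2E,6R)-6-hydroxy-2,6-dimethylocta-2,7-dien-1-yl acetate
Conditions: Ac2O (1.1 equiv), pyridine, CH2Cl2, 0 °C
Reagents that add atoms: acetic anhydride CC(=O)OC(C)=O
Why: Chemoselective O-acylation, since the primary allylic alcohol reacts far faster than the tertiary one.

Step 4
Reactants: 6 (2E,6R)-6-hydroxy-2,6-dimethylocta-2,7-dien-1-yl acetate
Product: 9 (1R,2S,3S)-2-(bromomethyl)-1-methyl-3-(prop-1-en-2-yl)cyclopentan-1-ol, via open allylzinc 7 (not isolated), via cyclised alkylzinc 8 (not isolated)
Conditions: Pd(PPh3)4 (5 mol %), Et2Zn (5 equiv), Et2O, 35 °C; then NBS, THF, −40 °C; aq. NH4Cl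
Reagents that add atoms: N-bromosuccinimide O=C1CCC(=O)N1Br
Why: Palladium-catalysed zinc-ene reaction: Et2Zn converts the π-allylpalladium into 7, whose suprafacial type-I metallo-ene addition to the vinyl group places CH2Zn and isopropenyl cis; the zinc alkoxide should sit on the face of the migrating metal (chelation) and the larger methyl on the open face, and the C–Zn bond of 8 is then brominated.

Step 5
Reactants: 9 (1R,2S,3S)-2-(bromomethyl)-1-methyl-3-(prop-1-en-2-yl)cyclopentan-1-ol
Product: 10 (1R,2S,3S)-2-(bromomethyl)-3-(3-chloroprop-1-en-2-yl)-1-methylcyclopentan-1-ol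
Conditions: Ca(OCl)2, CO2 (s), CH2Cl2/H2O, 0 °C
Reagents that add atoms: calcium hypochlorite [Ca+2].[O-]Cl.[O-]Cl
Why: Ene-type allylic chlorination of a 1,1-disubstituted alkene by hypochlorous acid made in the flask: Cl+ adds to the terminal CH2 and a methyl proton is lost, so the double bond moves, no stereocentre is touched, and the alkyl bromide and tertiary alcohol are inert at 0 °C.

Step 6
Reactants: 3 (2S)-2-methyl-1-(2,4,6-trihydroxy-3-methylphenyl)butan-1-one; 10 (1R,2S,3S)-2-(bromomethyl)-3-(3-chloroprop-1-en-2-yl)-1-methylcyclopentan-1-ol
Product: 11 (2S)-1-[3-{2-[(1S,2S,3R)-2-(bromomethyl)-3-hydroxy-3-methylcyclopentyl]prop-2-en-1-yl}-2,4,6-trihydroxy-5-methylphenyl]-2-methylbutan-1-one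
Conditions: Pd(PPh3)4 (5 mol %), K2CO3, THF, rt
Reagents that add atoms: none
Why: Tsuji–Trost allylation: the 2-substituted π-allylpalladium has two equivalent CH2 termini, O-allylation is reversible under Pd(0), and C-attack at the only free ring position followed by re-aromatisation is the sink, while the unactivated primary bromide does not react at room temperature.

Step 7
Reactants: 11 (2S)-1-[3-{2-[(1S,2S,3R)-2-(bromomethyl)-3-hydroxy-3-methylcyclopentyl]prop-2-en-1-yl}-2,4,6-trihydroxy-5-methylphenyl]-2-methylbutan-1-one
Product: 13 spiro-triketone bearing an exocyclic methylene in place of the six-ring C(CH3)(OH) of 14 (all other stereocentres as in 14), via prenylated dienolone 12 (not isolated)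
Conditions: i) Pd2(dba)3·CHCl3 (2.5 mol %), (R,R)-DACH-phenyl Trost ligand (6 mol %), tert-butyl prenyl carbonate (1.1 equiv), toluene/THF, 0 °C to rt; ii) Cs2CO3 (2.5 equiv), DMF, 60 °C; acidic work-up
Reagents that add atoms: tert-butyl 3-methylbut-2-en-1-yl carbonate CC(C)=CCOC(=O)OC(C)(C)C
Why: Ionisation of the carbonate gives a chiral π-prenylpalladium that is attacked at its unsubstituted terminus by the phenolate of 11 through the methyl-bearing ring carbon, giving 12 (closest known type: palladium-catalysed asymmetric allylic dearomatisation of acylphloroglucinols and naphthols). Added Cs2CO3 then forms the dienolate, whose only remaining nucleophilic carbon lies between two C–O carbons, already bears the allylic CH2, and displaces the primary bromide (intramolecular enolate C-alkylation, as in the gem-dialkylation that leads to lupulone-type triketones). The single ring that closes is the cyclohexane, by a 6-exo-tet SN2 reaction. The C(Me)(prenyl) centre is set by the ligand pocket, which selects one face of the flat arene, and the spiro centre by 1,3-induction: the CH2Br arm should reach the planar dienolate on the face that carries the small methyl group, anti to the prenyl chain. Site selectivity in the first event rests on sterics (methyl-bearing carbon versus the carbon with the branched allyl chain) and on reversible O-allylation, and the order of events rests on the inertness of the β-branched bromide until base and heat are applied. C- over O-alkylation in the closure is secured by ring size, since either flanking oxygen would have to form an eight-membered ether, and the un-ionised tertiary alcohol should not compete with the dienolate of so strong a carbon acid.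

Step 8
Reactants: 13 spiro-triketone bearing an exocyclic methylene
Product: 14 target
Conditions: Mn(dpm)3 (20 mol %), PhSiH3 (2.2 equiv), O2 (1 atm), i-PrOH/CH2Cl2, 0 °C
Reagents that add atoms: dioxygen O=O
Why: Mukaiyama hydration (metal-hydride hydrogen-atom transfer, O2 capture, reduction of the peroxide): the hydrogen atom should go faster to the unhindered terminal CH2 of the 1,1-disubstituted alkene than to the trisubstituted prenyl alkene. The tertiary ring radical should then take up O2 on the face away from the axial carbonyl arm of the spiro centre (1,3-diaxial shielding by the ketone between the two quaternary carbons), which puts OH equatorial and methyl axial as in 14.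

Compound list
1 | 2-methylphloroglucinol | Cc1c(O)cc(O)cc1O | starting material
2 | (S)-2-methylbutanoyl chloride | CC[C@H](C)C(Cl)=O | starting material
3 | (2S)-2-methyl-1-(2,4,6-trihydroxy-3-methylphenyl)butan-1-one | CC[C@H](C)C(=O)c1c(O)cc(O)c(C)c1O | intermediate
4 | (R)-(−)-linalool | CC(C)=CCC[C@@](C)(O)C=C | starting material
5 | (2E,6R)-2,6-dimethylocta-2,7-diene-1,6-diol | OC/C(C)=C/CC[C@@](C)(O)C=C | intermediate
6 | (2E,6R)-6-hydroxy-2,6-dimethylocta-2,7-dien-1-yl acetate | CC(=O)OC/C(C)=C/CC[C@@](C)(O)C=C | intermediate
7 | open allylzinc (ethylzinc alkoxide of the (E)-allyl ethylzinc) | CC[Zn]C/C(C)=C/CC[C@@](C)(O[Zn]CC)C=C | intermediate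
8 | cyclised alkylzinc (all-cis CH2ZnEt, isopropenyl and OZnEt on the cyclopentane) | CC[Zn]C[C@H]1[C@H](CC[C@@]1(C)O[Zn]CC)C(C)=C | intermediate
9 | (1R,2S,3S)-2-(bromomethyl)-1-methyl-3-(prop-1-en-2-yl)cyclopentan-1-ol | BrC[C@H]1[C@H](CC[C@@]1(C)O)C(C)=C | intermediate
10 | (1R,2S,3S)-2-(bromomethyl)-3-(3-chloroprop-1-en-2-yl)-1-methylcyclopentan-1-ol | BrC[C@H]1[C@H](CC[C@@]1(C)O)C(=C)CCl | intermediate
11 | C-allylated acyl(methyl)phloroglucinol, cyclopentyl part (1S,2S,3R), acyl part (2S) | CC[C@H](C)C(=O)c1c(O)c(C)c(O)c(CC(=C)[C@H]2CC[C@@](C)(O)[C@H]2CBr)c1O | intermediate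
12 | prenylated dienolone: ring carbon C(Me)(prenyl) R, chain as in 11 | CC[C@H](C)C(=O)C1=C(O)[C@@](C)(CC=C(C)C)C(=O)C(CC(=C)[C@H]2CC[C@@](C)(O)[C@H]2CBr)=C1O | intermediate
13 | spiro-triketone with exocyclic methylene (14 minus water), spiro carbon R, C(Me)(prenyl) R, cis-fused hydrindane | CC[C@H](C)C(=O)C1=C(O)[C@@](C)(CC=C(C)C)C(=O)[C@]2(C[C@H]3[C@H](CC[C@@]3(C)O)C(=C)C2)C1=O | intermediate
14 | target | CC[C@H](C)C(=O)C1=C(O)[C@@](C)(CC=C(C)C)C(=O)[C@]2(C[C@H]3[C@H](CC[C@@]3(C)O)[C@](C)(O)C2)C1=O | target

Total step count: 8. Longest linear sequence: 7 steps (4 → 5 → 6 → 9 → 10 → 11 → 13 → 14).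

Steps most likely to fail

Step 7. The prenyl cation equivalent may be taken up at the chain-bearing ring carbon. The ligand may differentiate the faces of the arene poorly. The 1,3-induction by methyl versus prenyl in the ring closure may also be weak.
- The fallback inverts the order of the two alkylations; it sets out from 11 and comes back at 13.
- Compound 11 is first closed with Cs2CO3 in DMF. This is an alkylative dearomatisation, and the chain-bearing carbon is the only one that can reach the bromide. It gives the prenyl-free spiro-dienol F1, whose two spiro epimers are separated by chromatography.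
- In F1 only the methyl-bearing carbon is left as a carbon nucleophile. It is prenylated with prenyl bromide under a cinchonidinium phase-transfer catalyst (CsOH·H2O, toluene, −20 °C), so that the catalyst alone decides the last quaternary centre. This gives 13.

Step 8. Hydrogen-atom transfer to the prenyl alkene, sequestration of the metal by the triketone, and unselective capture of O2 by the ring radical may erode the outcome.
- The fallback is ionic instead of radical; it sets out from 13 and comes back at 14.
- Oxymercuration with Hg(OAc)2 in THF/H2O should discriminate strongly for the 1,1-disubstituted alkene over the trisubstituted one. Water should open the mercurinium ion from the less shielded face to give the hydroxy-organomercurial F2.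
- Demercuration of F2 with NaBH4/NaOH gives 14.

Step 4. Ethyl transfer or reduction of the π-allylpalladium may outrun the umpolung, and the induction from the carbinol centre may be weak.
- The fallback avoids palladium and zinc; it sets out from 5 and comes back at 9.
- Diol 5 is converted with MsCl, LiCl and s-collidine in DMF into the allylic chloride F3.
- The hydroxyl group of F3 is deprotonated with MeMgCl and magnesium is inserted in THF.
- The allyl Grignard reagent is warmed to 65 °C, where the kinetically cis-selective magnesium-ene cyclisation should give the cyclised Grignard reagent F4.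
- Bromination of F4 with NBS gives 9.

Further compounds
F1 | step 7 | prenyl-free spiro-dienol (spiro centre and hydrindane as in 13, ring carbon C–CH3 still sp2) | CC[C@H](C)C(=O)C1=C(O)C(C)=C(O)[C@]2(C[C@H]3[C@H](CC[C@@]3(C)O)C(=C)C2)C1=O
F2 | step 8 | hydroxy-organomercurial (14 with CH2HgOAc in place of the six-ring carbinol methyl) | CC[C@H](C)C(=O)C1=C(O)[C@@](C)(CC=C(C)C)C(=O)[C@]2(C[C@H]3[C@H](CC[C@@]3(C)O)[C@](C[Hg]OC(C)=O)(O)C2)C1=O
F3 | step 4 | (3R,6E)-8-chloro-3,7-dimethylocta-1,6-dien-3-ol | ClC/C(C)=C/CC[C@@](C)(O)C=C
F4 | step 4 | cyclised Grignard reagent (all-cis CH2MgCl, isopropenyl and OMgCl) | Cl[Mg]C[C@H]1[C@H](CC[C@@]1(C)O[Mg]Cl)C(C)=C
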